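- spring: starting material 0.18 M; second substrate 0.060 M; partner 0.132 M; free catalyst 0.11 mM; impurity 77 µM; run made earlier
- flask: starting material 0.12 M; second substrate 0.0600 M; partner 0.132 M; free catalyst 0.11 mM; impurity 77 µM; time 20 h
spring run (percent of the starting material charged)

| time / min | target / % |
|---|---|
| 10.0 | 6.6 |
| 30.0 | 11.7 |
| 60.0 | 12.7 |
| 80.0 | 14.1 |
| 120 | 13.6 |

(standard deviation of a reading: 0.5 percentage points)
1. the moment within 20 h at which there is most target
2. the amount of target, in percent of the starting material charged, at that time

- I start from the amounts: c_impurity is 77 µM and c_free catalyst is 0.11 mM, so I fold them into the poison ratio, impurity charged per catalyst charged, c_impurity / c_free catalyst: 0.700.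
- My assumption is that one impurity takes one catalyst for good. Below one, the ratio is then the share of catalyst that ends up spent once the impurity is used up, and in this flask 30.0% escapes. The spring run has the same ratio, 0.700, so I do not read its reading of 14.1% at 80.0 min as a flask whose whole catalyst has died.
- One number is not enough. The spring run and this flask share the ratio, although their starting material differs. I therefore commit to the catalyst's fate, not to height or time.
- The forecast gives 16% at 3 h and says: “Beyond that the curve is flat”.
- This flask gives 15.8% at 1.32 h.

    starting material + free catalyst ⇌ catalyst intermediate A (K = 72.9 M⁻¹, k = 9860 M⁻¹ h⁻¹)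
    partner + catalyst intermediate A → free catalyst + target (k = 25600 M⁻¹ h⁻¹)
    second substrate + free catalyst ⇌ catalyst intermediate B (K = 7.20 M⁻¹, k = 7210 M⁻¹ h⁻¹)
    partner + catalyst intermediate B → free catalyst + second product (k = 5860 M⁻¹ h⁻¹)
    partner → decomposed reagent (k = 3.27 h⁻¹)
    target + free catalyst ⇌ isomer of the product + free catalyst, rate k6*[free catalyst]*[target] forward; the back reaction follows from the equilibrium constant (K = 1.37, k = 5620 M⁻¹ h⁻¹)
    free catalyst + impurity → spent catalyst (k = 83900 M⁻¹ h⁻¹)

- In this flask, at 0.175 h, the half-life of partner by its decomposition is 0.21 h, shorter than the best time, and at the best time partner stands at 0.456% of its charge beside 0.109 M of decomposed reagent. After that, target falls to 11.4% at 20.0 h while isomer of the product reaches 5.71%. Spent catalyst there is 70.0% of the catalyst charged, against a poison ratio of 0.700. The neighbour with 4.4 × 10⁻⁵ M of free catalyst has a ratio of 1.75, so I reckon 42.9% of its impurity left over, and at 20.0 h it holds 42.9%.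

The runs were computed for substances that don't exist; the scatter is artificial.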